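The numbers were set for the occasion; what happens was integrated by code.

Temperature was what set these flasks apart, and the question was how much target each one held at the end.

| flask | substrate | partner | capture agent | temperature | time |
|---|---|---|---|---|---|
| violet | 0.10 M | 0.200 M | 0.0100 M | 65 °C | 15 min |
| ochre | 0.10 M | 0.200 M | 0.0100 M | 95 °C | 15 min |
| grey | 0.10 M | 0.200 M | 0.0100 M | 80 °C | 15 min |

    substrate ⇌ open intermediate (K1 = 1.2, k1 = 0.047 /min, Ea1 = 114 kJ/mol, ΔH1 = −40.0 kJ/mol)
    partner → second intermediate (k2 = 0.099 /min, Ea2 = 109 kJ/mol)
    open intermediate + second intermediate → target (k3 = 0.46 /M/min, Ea3 = 61.0 kJ/mol)
    2 second intermediate → homo product (k4 = 0.16 /M/min, Ea4 = 56.0 kJ/mol)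
    second intermediate + capture agent → trapped intermediate (k5 = 0.81 /M/min, Ea5 = 63.0 kJ/mol)
    substrate + target → side product (k6 = 1.2 /M/min, Ea6 = 68.0 kJ/mol)
    (constants at 80 °C)

- in percentages every species weighs as the substrate in it: one side product counts as two
- a step written with two of one species runs at k times the square of its concentration and takes two of it each time
- the constants hold at 80 °C; other temperatures follow from the activation energies and enthalpies

* which flask leads in amount of target, in percent of the substrate charged ("all alike" within 1.5 percentage points) (violet / ochre / grey / all alike)
* how much target is there at the end, in percent of the substrate charged: violet
* how much target is there at the end, in percent of the substrate charged: ochre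
* how much target is there at the end, in percent of the substrate charged: grey

- I looked for the concentration that sets the order of the rate. Target forms at its constant times c(open intermediate) times c(second intermediate). It is lost at its constant times c(substrate) times c(target), which is pseudo-first-order in target.
- I moved constants off the reference temperature by the shift in K. Enthalpy and activation energy share one temperature term, so each constant scales as that shift raised to activation energy over enthalpy.
- In ochre the ring equilibrium relaxes with a half-life of 1.24 min, shorter than the run. So c(open intermediate) over c(substrate) stood near K, 0.689.
- I set making equal to loss, and c(substrate) cancelled. With a making constant of 1.07 /M/min and a loss constant of 3.08 /M/min, ochre had a ceiling ratio, K times making over loss, the target held per second intermediate at balance, 0.240.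
- So I needed c(second intermediate), and it has two limits. One is what partner has delivered. The other treats the charge as delivered at once, with the inverse concentration growing by 2 times the homo constant per minute.
- The homo limit was lower than supply in ochre, giving 0.0648 M. It was also lower in grey, giving 0.102 M.
- In violet supply was lower, giving 0.0498 M.
- My first way was the ceiling. It gave ochre 15.5% and grey 46.9%.
- My second way was filling, which ignores loss, so it errs high. The target made is the making rate summed over the run. Its share of final rate times time depends on how fast both intermediates climb.
- I took c(open intermediate) from the relaxing equilibrium: 0.0408 M in ochre, 0.0396 M in grey, 0.0115 M in violet.
- In ochre partner's half-life was 1.54 min, so both intermediates climbed within minutes, and I took final rate times time as the upper figure for filling, 42.5%. That stood above the ceiling. Both ways use the same making constant and the same c(second intermediate), so neither checks the other. Target approaches the ceiling in about 5.48 min in ochre, shorter than the run, so in ochre filling was the one that cheated, and I kept the ceiling.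
- In grey partner's rate constant was 0.099 /min and the relaxation rate 0.0862 /min, so I let both intermediates rise together at partner's rate. Averaging the product of those two rises over the run gave a share of 0.464, and filling gave 12.9%. In grey the ceiling was the one that cheated, because target approaches it in about 18.3 min, longer than the run.
- In violet partner's rate constant times the run was 0.286, so I let both intermediates rise about in line with time, and the share for two straight rises is a third. Filling in violet came to 0.524%. My reckoning put ochre in the lead.
- The forecast also named ochre, with 0.55% in violet, 16% in ochre and 11.5% in grey, and called them “rough bench estimates”. It put grey lower than I did.
- The simulation gave ochre the lead, with 0.446% in violet, 15.5% in ochre and 8.68% in grey.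
- Ochre had not come to rest at 15.0 min. Its c(second intermediate) read 0.0609 M, and the ceiling ratio turned that into 14.6%, beside the target reading. The neighbour like ochre but with 0.34 M of partner read 0.0800 M, so the ratio gave 19.2%, and that flask held 20.4%. At 150 min ochre's c(second intermediate) stood at 0.00703 M, its side product at 92.4% and its target at 5.32%.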